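All runs come from a simulation for an exercise, noise included.

Read at 15 min, a flask has had longer to leak than any run so far was watched, and Sunday's, the hottest, stops at 4.00 min. You asked for a quick number, and your hunch is that a closing balance means nothing leaks. Test that first.

| flask | starting material | partner | second substrate | protic impurity | temperature | remark | time |
|---|---|---|---|---|---|---|---|
| Thursday's | 5 mM | 6 mM | 20 mM | 0.20 mM | 35 °C | run made earlier |  |
| Sunday's | 20 mM | 6 mM | 20 mM | 0.20 mM | 60 °C | run made earlier |  |
| Saturday's | 10 mM | 6 mM | 20 mM | 0.10 mM | 35 °C | run made earlier |  |
| south-west | 10 mM | 6.00 mM | 20.0 mM | 0.200 mM | 40 °C |  | 15 min |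
| north | 10 mM | 6.00 mM | 20.0 mM | 0.200 mM |  | at 40 °C until 8.0 min, from then on at 80 °C | 15 min |
| west | 10 mM | 6.00 mM | 20.0 mM | 0.200 mM | 60 °C |  | 15 min |
| south | 10 mM | 6.00 mM | 20.0 mM | 0.200 mM | 80 °C |  | 15 min |

| run | time / min | target / % | starting material / % |
|---|---|---|---|
| Thursday's | 0.667 | 3 | 98 |
| Thursday's | 1.50 | 4 | 94 |
| Thursday's | 4.00 | 10 | 90 |
| Thursday's | 10.0 | 13 | 85 |
| Sunday's | 1.00 | 9 | 88 |
| Sunday's | 2.00 | 15 | 85 |
| Sunday's | 4.00 | 18 | 83 |
| Saturday's | 1.00 | 3 | 98 |
| Saturday's | 3.00 | 6 | 95 |
| Saturday's | 6.00 | 10 | 88 |
| Saturday's | 10.0 | 13 | 86 |

(scatter of a reading: 1.5 percentage points)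

- the numbers in the tables scatter with a standard deviation of 1.5 percentage points
- steps under discussion: starting material + partner <-> target; second substrate + partner <-> second product; second substrate + protic impurity -> quenched substrate; target -> over-reaction product

- the best flask by amount of target, in percent of the starting material charged; "all alike" if 1.5 percentage points covers them all (south-west / north / west / south / all alike)
- amount of target at the end, in percent of the starting material charged, south-west
- amount of target at the end, in percent of the starting material charged, north
- amount of target at the end, in percent of the starting material charged, west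
- amount of target at the end, in percent of the starting material charged, south

Take Sunday's run, hotter than the other two, with c(starting material) at 20 mM. At its last reading, 4.00 min, target and starting material add up to 101%. Each reading scatters by 1.5 percentage points, so allow two standard deviations of the sum: a hidden loss of 3.2 points still fits.

Now replace the target curve by its mean. The target readings of that run average 14.0%, and a first-order loss takes constant times mean times time. That gives 0.0579 /min: the loss ceiling, the first-order constant for the loss of target above which Sunday's readings ought to show a gap. Check the error. The trapezoid through zero gives a mean of 12.4% and a ceiling of 0.0655 /min, so the reading stands, roughly.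

Its half-life is 12.0 min, shorter than the time of reading. So your closing balance doesn't clear west, at 60 °C. South and north reach 80 °C, hotter than Sunday's, so a ceiling read at 60 °C gives them no cover. Bet on west, and distrust the hot flasks.

The forecast gives 16.5% for south-west, 32% for north, 24.5% for west and 30% for south, picks north, and holds that “over-reaction is not visible up to 60 °C”.

The flasks give 19.1% in south-west, 10.3% in north, 27.5% in west and 1.91% in south, so west is best.

    starting material + partner ⇌ target (K = 3000 /M, k = 6.50 /M/min, Ea = 61.0 kJ/mol, ΔH = −4.00 kJ/mol)
    second substrate + partner ⇌ second product (K = 210 /M, k = 6.70 /M/min, Ea = 47.0 kJ/mol, ΔH = −52.0 kJ/mol)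
    second substrate + protic impurity → quenched substrate (k = 560 /M/min, Ea = 44.0 kJ/mol)
    target → over-reaction product (k = 0.00380 /min, Ea = 103 kJ/mol)
    (constants at 40 °C)

West ends with 14.5% of over-reaction product beside 27.5% of target; with that end value as the mean, its constant is 0.0351 /min, below the ceiling. North held 15.1% of target and 0.287% of over-reaction product at the change, 8.0 min. Then north's target had a half-life by the loss to over-reaction product of 2.1 min at 8.79 min, a constant of 0.336 /min, above the ceiling, and north ended with 44.0% of over-reaction product and 10.3% of target.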